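**Conventions and assumptions**

- Locants: chromene numbering for the core (O1, C2, C3, C4, C4a, C5, C6, C7, C8, C8a). Ring A is the carbocycle C4a–C8a, ring B the pyran. The chain on C8 is C1'H2–C2'H–C3'H2–C4'H=C5'(CH3)–CO2H.
- Assumption on tautomers: dearomatized compounds are drawn as the C7-enol/C5-keto tautomer, and CIP letters refer to that drawing. The target is then (8S,2'R).
- Assumption on the catalyst: of the pseudoenantiomeric cinchonidinium and cinchoninium salts, the one that delivers the required C8 configuration is meant.

## Analysis of the target

The target is a dearomatized acylphloroglucinol. Ring A (C4a, C5, C6, C7, C8, C8a) is a cyclohexadienone with a 5-keto group, a 6-benzoyl group and a 7-enol hydroxyl, and it is fused along C4a–C8a to ring B, a 2,2-dimethyl-2H-pyran (O1, C2, C3=C4). C8 is an all-carbon quaternary stereocentre that carries a prenyl group and the chain C1'H2–C2'H(isopropenyl)–C3'H2–C4'H=C5'(CH3)CO2H, whose trisubstituted alkene is E. The second stereocentre, C2', is an acyclic methine 1,3-related to C8 across the C1' methylene; no ring of the target joins the two, so their relative configuration cannot be held by anything that survives to the end. Sensitive groups are the acidic, chelating β-triketone (ambident O/C reactivity, acid-induced cyclization onto prenyl), the acid-labile chromene, and the C3' methylene flanked by two alkenes. In addition, any intermediate with a carbonyl on C2' can lose the C8 substituent by retro-Michael cleavage with re-aromatization of ring A. The difficulty is to create quaternary C8 enantioselectively between two oxygenated sp2 carbons and then to relay that configuration to a conformationally free methine two bonds away. The strategy rests on the C8–C1'–C2' unit: if the isopropenyl group on C2' is carried as a formyl group, C8–C1' is the β-bond of a 2-substituted acrolein and C2' is an epimerizable aldehyde α-carbon. Its carbonyl then lies within reach of the C7 enol oxygen, so a temporary lactol ring O–C7–C8–C1'–C2'–CH(OH) can tie C2' to C8.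

## Retrosynthetic reasoning

**17 to 16.** The acid is unmasked last by saponification of methyl ester 16. A free carboxylic acid would consume organometallic reagents and complicate the phase-transfer step, and once the isopropenyl group is in place no base-labile stereocentre remains.

**16 to 15 to 14 to 13.** The C=CH2 bond of the isopropenyl group is cut to methyl ketone 15 (carbonyl methylenation). The ketone is traced to carbinol 14, and the C–CH3 bond of 14 is cut to the aldehyde that is masked in lactol 13. An isopropenyl group offers no handle on C2', whereas a formyl group makes C2' epimerizable and can be locked to the C7 oxygen. The forward steps must add one methyl nucleophile to a lactol beside an enoate ester, oxidize beside a free vinylogous acid, and methylenate without base.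

**13 to 5 and 10 (key disconnection).** The C8–C1' bond and the lactol C–O bond are cut. This is the only cut that separates an aromatic nucleus, chromene 5, from the complete side chain, acrolein 10. The forward reaction makes the quaternary centre and dearomatizes ring A in one event. Cutting C1'–C2' would need an alkylation beside a neopentyl centre. Cutting the prenyl–C8 bond last would leave C2' to be controlled on its own. The forward step has to choose C8 over C4a and oxygen, set C8 by catalyst control, and then let the lactol ring equilibrate C2'.

**5 to 3 and 4, then 3 to 1 and 2.** Ring B is cut at O1–C2 and C4–C4a, which corresponds to condensation of prenal 4 at the one free ring carbon of 3 followed by oxa-6π closure. The prenyl C–C bond of 3 is cut to benzophenone 1 and bromide 2. Both rings and the benzoyl group thus come from a commercial aromatic compound in two steps.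

**10 to 9, then 9 to 7 and 8, then 7 to 6.** The exocyclic methylene of 10 is removed (α-methylenation of aldehyde 9). The E enoate of 9 is cut by a Wittig disconnection to succinaldehyde 7 and stabilized ylide 8, and 7 comes from its cyclic acetal 6. The enoate is therefore in place before the key step, and nothing has to be built on the chain afterwards.

## Alternatives that were turned down

**Alternative 1:** ring A by transposition of a pyran-2,4-dione.
- Disconnection: the C6–C7 bond of ring A. The precursor is pyrandione A1, a 3,3-disubstituted 6-phenacyl-2H-pyran-2,4(3H)-dione. Its C3 is the future C8 and already carries prenyl and the whole chain, its lactone carbonyl is the future C7, and its phenacyl CH2 is the future C6.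
- Forward key step: NaOMe or Mg(OMe)2 opens the enol lactone to a methyl ester. The doubly activated phenacyl carbanion then acylates that ester (Claisen/Dieckmann closure) to give trione A2, which has ring A and the benzoyl group but a C4a methylene and no ring B.
- For: there is no dearomatization, hence no C8/C4a/oxygen site question. Only a six-membered closure is possible. The benzoyl group arrives with the ring.
- Against: the key step creates no stereocentre, so quaternary C8 and C2' must both be made beforehand on A1, which means an asymmetric 3,3-dialkylation with a β-branched chain plus separate control of C2'. Methoxide can also cleave the non-enolizable β-keto ester by retro-Claisen reaction. Ring B is still missing in A2, and annulation with 4 must then choose between the C8a and C5 oxygens on a late chiral intermediate.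
- Comparison: alternative 1 is stronger on regiochemical certainty of the ring-forming step. The chosen route instead gets rings A and B and the benzoyl group in two steps and uses its key step to create both stereocentres; alternative 1 would be several steps longer.

**Alternative 2:** tethered glyoxylate ene reaction on a gem-diprenyl dienone.
- Disconnection: the C2'–C3' bond. The precursor is A3, the 8,8-diprenyl dienone (C8 prochiral) whose C7 oxygen carries a glyoxylate ester.
- Forward key step: Cu(OTf)2 with a chiral bis(oxazoline) (divalent copper) chelates the glyoxylate. Its aldehyde undergoes a carbonyl-ene reaction with one of the two enantiotopic prenyl groups, bonding to the CH= carbon and taking a methyl hydrogen. This gives the isopropenyl group, C2'–C3', and seven-membered hydroxy lactone A4.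
- For: one step sets C8 (group selection) and C2' (face selection) and delivers the isopropenyl group directly. A3 needs no asymmetric synthesis, since a second dearomative prenylation of 5 would give its skeleton. On these two points it is stronger than the chosen route, which needs three steps to build the isopropenyl group.
- Against: the enol glyoxylate of a vinylogous acid is a mixed-anhydride-like acyl donor, labile to hydrolysis and acyl transfer. The ene reaction must pass through a medium-ring transition state constrained by the planar enol ester, with a trisubstituted alkene. The Lewis acid can trigger Prins-type closure or ionize the chromene. There is no thermodynamic correction of C2'. In A4, C3' carries a hydroxyl and C4' is at the acid oxidation level, so the endgame needs lactone opening, deoxygenation at C3' in a polyene (radical cyclization risk), adjustment to an aldehyde, olefination and hydrolysis.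
- Comparison: the chosen route carries the enoate chain intact and corrects C2' by equilibration; alternative 2 saves the methylenation sequence but spends more steps removing surplus oxygen.

**Alternative 3:** lactonization that relays C2' chirality to C8.
- Disconnection: the C7–O acyl bond of a lactone between a C2' carboxyl group and a ring oxygen. The precursor is A5, a 2,2-disubstituted cyclohexane-1,3,5-trione with C8 prochiral and a stereodefined C2' acid.
- Forward key step: carbodiimide and 4-dimethylaminopyridine activate the acid. It esterifies one of the two diastereotopic enol oxygens flanking C8 and gives six-membered enol lactone A6 with prenyl trans to the C3' chain.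
- For: C8 is set by substrate control from a stereocentre that auxiliary chemistry makes reliably, using the same ring argument as the chosen route (prenyl pseudo-axial, chain pseudo-equatorial). No asymmetric catalysis on a polyfunctional phenoxide is needed. On predictability of the C8 configuration this alternative is stronger than the chosen route.
- Against: A6 lacks both the benzoyl group and ring B. C-benzoylation at C6 normally uses nucleophilic catalysts that would open the activated enol lactone, and pyran annulation again has to choose between two oxygens. A5 requires a quaternary centre built by double C-alkylation with a sluggish β-branched electrophile. If C2' epimerization and acyl migration between the two oxygens both operate, the trans lactone is converted into its enantiomer, so the thermodynamic correction can erode enantiopurity.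
- Comparison: the chosen route has the whole skeleton after its key step and needs four further steps; alternative 3 needs a longer precursor synthesis and a longer, less selective finish.

Key step: step 6

## Route

Step 1
Reactants: 1 2,4,6-trihydroxybenzophenone; 2 prenyl bromide (1-bromo-3-methylbut-2-ene)
Product: 3 (2,4,6-trihydroxy-3-(3-methylbut-2-en-1-yl)phenyl)(phenyl)methanone
Conditions: 2 (0.9 equiv), 10% aq KOH, 0 → 23 °C
Reagents that add atoms: none
Why: C-alkylation of a phloroglucinol phenoxide in water, where hydrogen bonding to the oxygens favours attack through carbon; the two free ring carbons are equivalent and a slight deficit of 2 should limit the 3,5-diprenyl by-product.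

Step 2
Reactants: 3 (2,4,6-trihydroxy-3-(3-methylbut-2-en-1-yl)phenyl)(phenyl)methanone; 4 3-methylbut-2-enal
Product: 5 (5,7-dihydroxy-2,2-dimethyl-8-(3-methylbut-2-en-1-yl)-2H-chromen-6-yl)(phenyl)methanone
Conditions: 4 (1.5 equiv), ethylenediammonium diacetate (20 mol %), toluene, 110 °C
Reagents that add atoms: none
Why: Knoevenagel-type condensation at the only free ring carbon gives an ortho-quinone methide that closes by oxa-6π electrocyclization; closure is expected through the 4-OH, which is never chelated to the benzoyl carbonyl, as in chromene formation from 2,4-dihydroxyaryl ketones, and any isomer closed through the 6-OH is to be removed by chromatography.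

Step 3
Reactants: 6 2,5-dimethoxytetrahydrofuran
Product: 7 succinaldehyde (butanedial)
Conditions: H2O, 90 °C; MeOH/H2O distilled off; extraction into CH2Cl2; used at once
Reagents that add atoms: water, O
Why: Hydrolysis of a cyclic bis-acetal; removing methanol drives it to completion, and immediate use avoids oligomerization of the dialdehyde.

Step 4
Reactants: 7 succinaldehyde; 8 methyl 2-(triphenylphosphoranylidene)propanoate
Product: 9 methyl (E)-2-methyl-6-oxohex-2-enoate
Conditions: 8 added slowly to 7 (3 equiv), CH2Cl2, 0 → 23 °C
Reagents that add atoms: none
Why: Wittig olefination with a stabilized α-methyl ylide is E-selective for the trisubstituted enoate; the excess of dialdehyde and slow addition should suppress double olefination.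

Step 5
Reactants: 9 methyl (E)-2-methyl-6-oxohex-2-enoate
Product: 10 methyl (E)-5-formyl-2-methylhexa-2,5-dienoate
Conditions: 37% aq CH2O, pyrrolidine (10 mol %), EtCO2H (10 mol %), i-PrOH, 45 °C; product kept cold and used fresh
Reagents that add atoms: formaldehyde, C=O
Why: Amine-catalysed α-methylenation (enamine Mannich/aldol condensation then elimination) acts only on the aldehyde α-CH2, and the enoate ester is inert to the buffered amine.

Step 6
Reactants: 5 (5,7-dihydroxy-2,2-dimethyl-8-(3-methylbut-2-en-1-yl)-2H-chromen-6-yl)(phenyl)methanone; 10 methyl (E)-5-formyl-2-methylhexa-2,5-dienoate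
Product: 13 trans-lactol (hemiacetal between the C2' formyl carbon and the C7 oxygen; prenyl on C8 trans to the C3' chain on C2'; anomeric mixture), via open-chain aldehyde adduct 11 (not isolated), via lactol C2' epimer mixture 12 (not isolated)
Conditions: O-allyl-N-(9-anthracenylmethyl)cinchonidinium or -cinchoninium bromide (10 mol %, the one pseudoenantiomer that gives (8S)-11), CsOH·H2O (1.5 equiv), 4 Å MS, CH2Cl2, −50 °C; then AcOH (3 equiv), −50 → 23 °C; then pyrrolidine (20 mol %), 23 °C
Reagents that add atoms: none
Why: The cesium phenoxide of 5 is carried into CH2Cl2 as a chiral ammonium ion pair and adds through C8 to the unsubstituted β-CH2 of the 2-substituted acrolein 10; this is an asymmetric phase-transfer dearomative conjugate (Michael) addition of an acylphloroglucinol to an enal, the closest known reaction type, and protonation of the aldehyde enolate gives the triketonate aldehyde 11 as both C2' epimers. C8 is preferred over C4a, the only other ring carbon ortho and para to the oxygens, because attack there keeps the C3=C4 alkene conjugated to the new dienone and avoids a quaternary ring-fusion atom, while O-alkylation is an easily reversed oxa-Michael addition. The C8 configuration is set under catalyst control by the ammonium cation covering one face of the planar phenoxide at −50 °C. Ring closure is deferred to the acidic stage, because in base the triketonate is far less basic than a lactol alkoxide and stays open; once AcOH has protonated it, the C7 enol oxygen adds to the aldehyde in 6-exo-trig mode and gives the lactol ring O–C7–C8–C1'–C2'–CH(OH) of 12. Pyrrolidinium acetate then epimerizes C2' through the enamine of the small open-chain fraction while the lactol stays the resting state. In the lactol half-chair the prenyl group on C8 stands perpendicular to the ring A plane (pseudo-axial), so a cis C3' chain would be 1,3-diaxial to it and the equilibrium should drain to the trans isomer 13 with that chain pseudo-equatorial; C2' is thus set by thermodynamic ring control, and the anomeric centre does not matter. The step needs C2' epimerization to be faster than retro-Michael reversal, which would re-aromatize ring A and erase C8, and the weakly acidic buffer secures this by keeping the triketonate and any aldehyde enolate unpopulated.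

Step 7
Reactants: 13 trans-lactol
Product: 14 methyl (2E,5R)-5-{[(8S)-6-benzoyl-7-hydroxy-2,2-dimethyl-8-(3-methylbut-2-en-1-yl)-5-oxo-5,8-dihydro-2H-chromen-8-yl]methyl}-6-hydroxy-2-methylhept-2-enoate (both C6 carbinol epimers)
Conditions: MeMgBr (3 equiv), THF, −78 °C; aq NH4Cl at −78 °C
Reagents that add atoms: methylmagnesium bromide, C[Mg]Br
Why: Grignard addition to a lactol: the first equivalent deprotonates the hemiacetal, which collapses to the aldehyde and a magnesium triketonate that shields the ring A carbonyls; a second equivalent then adds to the aldehyde faster than it deprotonates C2' or attacks the enoate at −78 °C, and the carbinol configuration is irrelevant because it is oxidized next.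

Step 8
Reactants: 14 (carbinol from step 7)
Product: 15 methyl (2E,5R)-5-{[(8S)-6-benzoyl-7-hydroxy-2,2-dimethyl-8-(3-methylbut-2-en-1-yl)-5-oxo-5,8-dihydro-2H-chromen-8-yl]methyl}-2-methyl-6-oxohept-2-enoate
Conditions: Dess–Martin periodinane (1.3 equiv), NaHCO3, CH2Cl2, 0 → 23 °C
Reagents that add atoms: none
Why: Dess–Martin oxidation of a secondary alcohol under buffered, near-neutral conditions, which should neither epimerize C2' nor start a retro-Michael reaction; C6 of the vinylogous acid is fully substituted and offers no C–H for α-oxidation, and activated-DMSO oxidants are avoided because they alkylate 1,3-dicarbonyl enols.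

Step 9
Reactants: 15 (methyl ketone from step 8)
Product: 16 methyl (2E,5R)-5-{[(8S)-6-benzoyl-7-hydroxy-2,2-dimethyl-8-(3-methylbut-2-en-1-yl)-5-oxo-5,8-dihydro-2H-chromen-8-yl]methyl}-2,6-dimethylhepta-2,6-dienoate
Conditions: Cp2TiMe2 (4 equiv), toluene/THF, 65 °C, dark
Reagents that add atoms: bis(cyclopentadienyl)dimethyltitanium, C[Ti](C)(C1C=CC=C1)C1C=CC=C1
Why: Petasis methylenation through thermally formed Cp2Ti=CH2 is non-basic, so C2' (now α to a ketone) should neither epimerize nor undergo retro-Michael cleavage; one equivalent is spent on the acidic enol, whose titanium triketonate deactivates the ring A carbonyls, and the methyl ketone reacts faster than the conjugated ester.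

Step 10
Reactants: 16 (methyl ester from step 9)
Product: 17 (2E,5R)-5-{[(8S)-6-benzoyl-7-hydroxy-2,2-dimethyl-8-(3-methylbut-2-en-1-yl)-5-oxo-5,8-dihydro-2H-chromen-8-yl]methyl}-2,6-dimethylhepta-2,6-dienoic acid
Conditions: LiOH·H2O (5 equiv), THF/MeOH/H2O 3:1:1, 23 → 40 °C; then 1 M HCl to pH 3
Reagents that add atoms: lithium hydroxide, [Li+].[OH-]
Why: Saponification of the enoate ester; ring A is present as its lithium triketonate and is inert to hydroxide, C8 is quaternary and C2' no longer carries an acidifying group, so no stereocentre is at risk.

## Compound list

1 | 2,4,6-trihydroxybenzophenone | O=C(c1ccccc1)c1c(O)cc(O)cc1O | starting material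
2 | prenyl bromide (1-bromo-3-methylbut-2-ene) | CC(C)=CCBr | starting material
3 | (2,4,6-trihydroxy-3-(3-methylbut-2-en-1-yl)phenyl)(phenyl)methanone | CC(C)=CCc1c(O)cc(O)c(C(=O)c2ccccc2)c1O | intermediate
4 | 3-methylbut-2-enal | CC(C)=CC=O | starting material
5 | (5,7-dihydroxy-2,2-dimethyl-8-(3-methylbut-2-en-1-yl)-2H-chromen-6-yl)(phenyl)methanone | CC(C)=CCc1c(O)c(C(=O)c2ccccc2)c(O)c2C=CC(C)(C)Oc12 | intermediate
6 | 2,5-dimethoxytetrahydrofuran | COC1CCC(OC)O1 | starting material
7 | succinaldehyde (butanedial) | O=CCCC=O | intermediate
8 | methyl 2-(triphenylphosphoranylidene)propanoate | COC(=O)C(C)=P(c1ccccc1)(c1ccccc1)c1ccccc1 | starting material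
9 | methyl (E)-2-methyl-6-oxohex-2-enoate | O=CCC/C=C(\C)C(=O)OC | intermediate
10 | methyl (E)-5-formyl-2-methylhexa-2,5-dienoate | C=C(C=O)C/C=C(\C)C(=O)OC | intermediate
11 | methyl (2E)-6-[(8S)-6-benzoyl-7-hydroxy-2,2-dimethyl-8-(3-methylbut-2-en-1-yl)-5-oxo-5,8-dihydro-2H-chromen-8-yl]-5-formyl-2-methylhex-2-enoate, both C5 (= C2') epimers, formed as its triketonate | O=CC(C/C=C(\C)C(=O)OC)C[C@@]1(CC=C(C)C)C(O)=C(C(=O)c2ccccc2)C(=O)C2=C1OC(C)(C)C=C2 | intermediate (not isolated)
12 | lactol of 11 (hemiacetal O–C7–C8–C1'–C2'–CH(OH)), both C2' epimers, anomeric mixture; C8 as in 13 | OC3C(C/C=C(\C)C(=O)OC)C[C@@]1(CC=C(C)C)C(O3)=C(C(=O)c2ccccc2)C(=O)C2=C1OC(C)(C)C=C2 | intermediate (not isolated)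
13 | trans-lactol: 6-benzoyl-2,2-dimethyl-5-oxo-chromene core whose C7 oxygen is bonded to the hemiacetal carbon; C8 bears prenyl, C2' bears the (E)-3-(methoxycarbonyl)but-2-enyl chain trans to prenyl; anomeric mixture; C2' is R and C8 is R by CIP (same spatial arrangement at C8 as in 17, the letter changes because the lactol oxygen raises the rank of C7) | OC3[C@H](C/C=C(\C)C(=O)OC)C[C@@]1(CC=C(C)C)C(O3)=C(C(=O)c2ccccc2)C(=O)C2=C1OC(C)(C)C=C2 | intermediate
14 | methyl (2E,5R)-5-{[(8S)-6-benzoyl-7-hydroxy-2,2-dimethyl-8-(3-methylbut-2-en-1-yl)-5-oxo-5,8-dihydro-2H-chromen-8-yl]methyl}-6-hydroxy-2-methylhept-2-enoate, both C6 epimers | CC(O)[C@H](C/C=C(\C)C(=O)OC)C[C@@]1(CC=C(C)C)C(O)=C(C(=O)c2ccccc2)C(=O)C2=C1OC(C)(C)C=C2 | intermediate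
15 | methyl (2E,5R)-5-{[(8S)-6-benzoyl-7-hydroxy-2,2-dimethyl-8-(3-methylbut-2-en-1-yl)-5-oxo-5,8-dihydro-2H-chromen-8-yl]methyl}-2-methyl-6-oxohept-2-enoate | CC(=O)[C@H](C/C=C(\C)C(=O)OC)C[C@@]1(CC=C(C)C)C(O)=C(C(=O)c2ccccc2)C(=O)C2=C1OC(C)(C)C=C2 | intermediate
16 | methyl (2E,5R)-5-{[(8S)-6-benzoyl-7-hydroxy-2,2-dimethyl-8-(3-methylbut-2-en-1-yl)-5-oxo-5,8-dihydro-2H-chromen-8-yl]methyl}-2,6-dimethylhepta-2,6-dienoate | C=C(C)[C@H](C/C=C(\C)C(=O)OC)C[C@@]1(CC=C(C)C)C(O)=C(C(=O)c2ccccc2)C(=O)C2=C1OC(C)(C)C=C2 | intermediate
17 | (2E,5R)-5-{[(8S)-6-benzoyl-7-hydroxy-2,2-dimethyl-8-(3-methylbut-2-en-1-yl)-5-oxo-5,8-dihydro-2H-chromen-8-yl]methyl}-2,6-dimethylhepta-2,6-dienoic acid (CNP0333091.1) | C=C(C)[C@H](C/C=C(\C)C(=O)O)C[C@@]1(CC=C(C)C)C(O)=C(C(=O)c2ccccc2)C(=O)C2=C1OC(C)(C)C=C2 | target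

## Step count and least certain steps

Total step count: 10. Longest linear sequence: 8 steps (steps 3, 4, 5, 6, 7, 8, 9 and 10); the chromene branch (steps 1 and 2) joins at step 6.

**Step 6 (key step).** Several processes can fail here.
- Facial selectivity at C8 may be poor, because the phenoxide of 5 is unsymmetrical and bears a chromene on one flank.
- The skipped dienal 10 may isomerize into conjugation or oligomerize under hydroxide before it is captured.
- Retro-Michael reversal with re-aromatization during the buffered equilibration would erode the C8 configuration.
- If the hydrogen-bonded open-chain enol competes with the lactol as the resting state, the thermodynamic bias at C2' weakens and equilibration stays incomplete.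
- Reversible aldol closure of the aldehyde onto C6 may divert material.

The fallback gives up asymmetric catalysis for resolution. It sets out from 5 and 10. Addition with Et3N (20 mol %) in CH2Cl2 at 0 °C, followed by the same AcOH/pyrrolidine equilibration, should give the racemic trans-lactol F1. Acetalization with (1R,2S,5R)-menthol (pyridinium p-toluenesulfonate, 4 Å MS, CH2Cl2) converts F1 into diastereomeric menthyl acetals, from which the menthyl acetal F2 of the required series is separated by chromatography or crystallization. Mild hydrolysis (AcOH/THF/H2O, 40 °C) of this activated acetal returns to the route at 13.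

**Step 2.** Ring closure through the chelated 6-OH instead of the 4-OH would give the regioisomeric chromene and lower the throughput. The fallback inverts the order of events and sets out from 1. Annulation of 1 with 4 under the same amine-salt catalysis is done first, on the symmetrical ring, where only the oxygen choice remains. The product (5,7-dihydroxy-2,2-dimethyl-2H-chromen-6-yl)(phenyl)methanone F3 is purified from its regioisomer at this simple stage. C-prenylation of F3 with 2 in aq KOH can then occur only at C8, the single free ring carbon, and returns to the route at 5.

**Step 4.** Double olefination and self-condensation of the dialdehyde may leave little mono-adduct. The fallback avoids a dialdehyde and sets out from 8. Wittig reaction of 8 with pent-4-enal (C=CCCC=O) gives methyl (E)-2-methylhepta-2,6-dienoate F4. Ozonolysis (O3, CH2Cl2, −78 °C, then PPh3) cleaves the electron-rich terminal alkene in preference to the electron-poor trisubstituted enoate and returns to the route at 9.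

**Step 8 (and the Grignard step before it).** Over-oxidation or iodine-mediated side reactions at the free, electron-rich vinylogous acid may compete with alcohol oxidation, and in step 7 partial C2' epimerization of the liberated aldehyde is possible. The fallback changes the oxidation level before the methyl group is added and sets out from 13, in which the enol is still masked. Lactol oxidation (n-Pr4N[RuO4] cat., N-methylmorpholine N-oxide, 4 Å MS, CH2Cl2) gives the fused enol lactone F5. This activated enol ester is opened at the acyl carbon by N,O-dimethylhydroxylamine (hydrochloride, Et3N, CH2Cl2, 0 °C) to the Weinreb amide F6. MeMgBr (3 equiv, THF, −20 °C) stops at the ketone stage through the chelated tetrahedral intermediate and returns to the route at 15, bypassing 14.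

**Step 9.** Protonolysis of the titanium reagent by the acidic enol, slow reaction of the α-branched ketone, or competing methylenation of the ester may leave the conversion incomplete. The fallback replaces the carbene transfer by a Peterson olefination and sets out from 15. Addition of Me3SiCH2MgCl in the presence of CeCl3 (THF, −78 → 0 °C; the cerium reagent is weakly basic) gives the β-hydroxysilane F7. Acid-promoted elimination (AcOH, THF, 40 °C) can only give the terminal alkene and returns to the route at 16.

## Further compounds

F1 | step 6 | racemic trans-lactol (racemate of 13; one enantiomer drawn) | OC3[C@H](C/C=C(\C)C(=O)OC)C[C@@]1(CC=C(C)C)C(O3)=C(C(=O)c2ccccc2)C(=O)C2=C1OC(C)(C)C=C2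
F2 | step 6 | (1R,2S,5R)-menthyl acetal of 13 (acetal centre unspecified) | CC(C)[C@@H]1CC[C@@H](C)C[C@H]1OC3[C@H](C/C=C(\C)C(=O)OC)C[C@@]4(CC=C(C)C)C(O3)=C(C(=O)c2ccccc2)C(=O)C2=C4OC(C)(C)C=C2
F3 | step 2 | (5,7-dihydroxy-2,2-dimethyl-2H-chromen-6-yl)(phenyl)methanone | Oc1cc2OC(C)(C)C=Cc2c(O)c1C(=O)c1ccccc1
F4 | step 4 | methyl (E)-2-methylhepta-2,6-dienoate | C=CCC/C=C(\C)C(=O)OC
F5 | step 8 | fused enol lactone (lactone carbonyl in place of the hemiacetal carbon of 13; prenyl trans to the C3' chain) | O=C3[C@H](C/C=C(\C)C(=O)OC)C[C@@]1(CC=C(C)C)C(O3)=C(C(=O)c2ccccc2)C(=O)C2=C1OC(C)(C)C=C2
F6 | step 8 | Weinreb amide: N-methoxy-N-methyl amide at the C2' carboxyl, ring A as the free triketone enol, (8S,2'R) | CON(C)C(=O)[C@H](C/C=C(\C)C(=O)OC)C[C@@]1(CC=C(C)C)C(O)=C(C(=O)c2ccccc2)C(=O)C2=C1OC(C)(C)C=C2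
F7 | step 9 | β-hydroxysilane: tertiary carbinol C(OH)(CH3)CH2SiMe3 on C2', both carbinol epimers, (8S,2'R) | C[Si](C)(C)CC(C)(O)[C@H](C/C=C(\C)C(=O)OC)C[C@@]1(CC=C(C)C)C(O)=C(C(=O)c2ccccc2)C(=O)C2=C1OC(C)(C)C=C2
A1 | alternative 1 | 3,3-disubstituted 6-(2-oxo-2-phenylethyl)-2H-pyran-2,4(3H)-dione carrying prenyl and the complete side chain (methyl ester) on C3 | C=C(C)[C@H](C/C=C(\C)C(=O)OC)C[C@@]1(CC=C(C)C)C(=O)OC(CC(=O)c2ccccc2)=CC1=O
A2 | alternative 1 | ring A benzoyl trione without ring B (C4a still CH2), methyl ester | C=C(C)[C@H](C/C=C(\C)C(=O)OC)C[C@@]1(CC=C(C)C)C(O)=C(C(=O)c2ccccc2)C(=O)CC1=O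
A3 | alternative 2 | 8,8-diprenyl 6-benzoyl-2,2-dimethyl-5-oxo-chromene whose C7 oxygen carries a glyoxylate ester | O=CC(=O)OC1=C(C(=O)c2ccccc2)C(=O)C2=C(OC(C)(C)C=C2)C1(CC=C(C)C)CC=C(C)C
A4 | alternative 2 | seven-membered hydroxy lactone from the ene reaction (carbinol configuration undefined) | C=C(C)[C@H]3C[C@@]1(CC=C(C)C)C(OC(=O)C3O)=C(C(=O)c2ccccc2)C(=O)C2=C1OC(C)(C)C=C2
A5 | alternative 3 | 2-prenyl-2-(side chain)cyclohexane-1,3,5-trione with a free carboxylic acid on C2' (drawn as the triketo tautomer) | OC(=O)[C@H](C/C=C(\C)C(=O)OC)CC1(CC=C(C)C)C(=O)CC(=O)CC1=O
A6 | alternative 3 | fused enol lactone, prenyl trans to the C3' chain, no benzoyl group and no ring B | O=C3[C@H](C/C=C(\C)C(=O)OC)C[C@@]1(CC=C(C)C)C(O3)=CC(=O)CC1=O
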